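**Plan**

1. Numbering: bicyclo[3.3.1] core C1–C9 (C1 isobutyryl bridgehead; C2, C4, C9 ketones; C3 quaternary carbon between C2 and C4; C5 geranyl bridgehead; C6H2, C7H, C8Me2); C10 = CH2 on C7, C11 = CH on C3, C12 = CMe2, C13/C14 = CH2CH2 back to C3; geranyl C1′–C10′.
2. Retrosynthesis cuts, in order: C1–C8 (cation–enol closure of ring B); C5–C1′ (geranyl bromide plus a tricyclic enol, the fragment union); C5–C6 (Pd-allylation closing the seven-membered ring); C1–C2 and C4–C5 (Claisen pair building trione ring A from a β-diketone); C7–C10 (Negishi acylation); C3–C11 (iodocarbocyclisation of a 4-pentenylmalonate).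
3. Forward ring order: cyclopentane (C3, C11–C14) → side chain C10–C7(=C6)–C8 → trione ring A spiro at C3 → seven-membered ring C3–C4–C5–C6–C7–C10–C11 → geranyl on C5 → ring B (C1–C8), which completes the bicyclo[3.3.1]nonane and the homoadamantane cage.
4. Enabling feature: C5 lies between the C4 and C9 carbonyls of a cyclohexane-1,3,5-trione ring (a latent phloroglucinol carbon), so it is a carbon nucleophile twice. Once C6 is tied to C11 across the seven-membered ring, only the face that geranyl occupies in the target is open, and quaternising C5 (sp2 → sp3) is what lets C8 reach C1.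
5. Stereochemistry: C11 from the Ti–TADDOLate iodocarbocyclisation; C3 from hydrolysing only the ester trans to the C11 side chain (this decides which ester carbon becomes C4 and which C2); C5 from the ring tether in the key step; C7 and C1 from the cage in the last closure. Helpers: the tertiary oxygen on C8 (leaves as water in the Pd step) and the C7=C8 alkene (latent C8 cation).

Key step: step 10

Assumption: the TADDOL enantiomer is chosen so that step 4 gives (R)-6. Enolisable triketones (15, 16, 18, F2) are written as one enol tautomer.

**Route**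

Step 1
Reactants: 1 methyl 3,3-dimethylpent-4-enoate
Product: 2 3,3-dimethylpent-4-en-1-ol
Conditions: LiAlH4, Et2O, 0 °C; H2O/NaOH work-up
Reagents that add atoms: none
Why: Standard LiAlH4 ester reduction that leaves the isolated terminal alkene untouched.

Step 2
Reactants: 2 3,3-dimethylpent-4-en-1-ol
Product: 3 5-iodo-3,3-dimethylpent-1-ene
Conditions: PPh3, I2, imidazole, CH2Cl2, 0 °C → rt
Reagents that add atoms: iodine, II
Why: Appel iodination, in which iodide displaces the oxyphosphonium group by SN2 at the unhindered primary carbon.

Step 3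
Reactants: 4 dimethyl malonate; 3 5-iodo-3,3-dimethylpent-1-ene
Product: 5 dimethyl 2-(3,3-dimethylpent-4-en-1-yl)propanedioate
Conditions: NaH, 4 (3 equiv), THF–DMF, 0 → 50 °C
Reagents that add atoms: none
Why: Malonic ester alkylation by SN2, with excess malonate to suppress dialkylation.

Step 4
Reactants: 5 dimethyl 2-(3,3-dimethylpent-4-en-1-yl)propanedioate
Product: 6 dimethyl (2R)-2-(iodomethyl)-3,3-dimethylcyclopentane-1,1-dicarboxylate
Conditions: I2, Ti(TADDOLate)2 (20 mol %), 2,6-dimethoxypyridine, CH2Cl2–THF, −78 → −40 °C
Reagents that add atoms: iodine, II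
Why: Titanium-enolate iodocarbocyclisation of a 4-pentenylmalonate, in which the Ti enolate attacks the iodine-activated alkene anti in a 5-exo mode helped by the gem-dimethyl tether, and the chiral Ti–TADDOLate sets C11 as (R).

Step 5
Reactants: 6 dimethyl (2R)-2-(iodomethyl)-3,3-dimethylcyclopentane-1,1-dicarboxylate; 7 2-acetoxy-2-methylpropanoyl chloride
Product: 9 dimethyl (2R)-2-(3-acetoxy-3-methyl-2-oxobutyl)-3,3-dimethylcyclopentane-1,1-dicarboxylate, via alkylzinc iodide 8 (not isolated)
Conditions: Zn dust, LiCl, THF, 40 °C; then 7, Pd(PPh3)4 (5 mol %), 0 °C → rt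
Reagents that add atoms: none
Why: LiCl-promoted zinc insertion into the primary C–I bond and Pd-catalysed Negishi acylation of the alkylzinc form C10–C7 without touching the esters, the acetate or the C11 centre.

Step 6
Reactants: 9 dimethyl (2R)-2-(3-acetoxy-3-methyl-2-oxobutyl)-3,3-dimethylcyclopentane-1,1-dicarboxylate
Product: 10 dimethyl (2R)-2-(3-acetoxy-3-methyl-2-methylidenebutyl)-3,3-dimethylcyclopentane-1,1-dicarboxylate
Conditions: Zn, CH2Br2, TiCl4, THF–CH2Cl2, 0 °C → rt
Reagents that add atoms: dibromomethane, BrCBr
Why: Takai–Lombardo methylenation converts the hindered α-acetoxy ketone into the C7=C6H2 alkene under non-basic conditions that spare the three esters, leaving a tertiary allylic C8–O unit as the later π-allyl precursor.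

Step 7
Reactants: 10 dimethyl (2R)-2-(3-acetoxy-3-methyl-2-methylidenebutyl)-3,3-dimethylcyclopentane-1,1-dicarboxylate
Product: 11 (1S,2R)-2-(3-hydroxy-3-methyl-2-methylidenebutyl)-1-(methoxycarbonyl)-3,3-dimethylcyclopentane-1-carboxylic acid
Conditions: KOH (3 equiv), MeOH–H2O, rt → 45 °C; then 1 M HCl, 0 °C
Reagents that add atoms: potassium hydroxide, [K+].[OH-]
Why: Saponification removes the acetate and hydrolyses only the geminal ester trans to the C11 side chain (the less shielded one, after which the carboxylate protects the other ester), so the acid carbon becomes C4 and the surviving ester carbon C2, which fixes the configuration of C3.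

Step 8
Reactants: 11 (1S,2R)-2-(3-hydroxy-3-methyl-2-methylidenebutyl)-1-(methoxycarbonyl)-3,3-dimethylcyclopentane-1-carboxylic acid; 12 5-methylhexane-2,4-dione
Product: 15 (1R)-1-(3-hydroxy-3-methyl-2-methylidenebutyl)-2,2-dimethyl-7-(2-methylpropanoyl)spiro[4.5]decane-6,8,10-trione (C6 carbonyl cis to the C1 side chain), via acyl imidazolide 13 (not isolated), via open-chain triketo ester 14 (not isolated)
Conditions: 11, CDI, THF, rt; added to the dianion of 12 (LDA, THF, −78 → 0 °C, 3.5 equiv) at −78 °C → rt, then 50 °C; 1 M HCl work-up
Reagents that add atoms: none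
Why: Polyketide-type assembly of a 2-acylcyclohexane-1,3,5-trione, in which the terminal carbanion of the β-diketone dianion is C-acylated by the acyl imidazolide (C4–C5) and the triketo ester polyanion then closes ring A by intramolecular Claisen condensation of the acyl-bearing carbon C1 onto the remaining ester (C1–C2), driven by formation of the strongly acidic triketone, with C3 and C11 carried through unchanged.

Step 9
Reactants: 15 the spirotrione of step 8
Product: 16 tricyclic triketone in which C5 of 15 is bonded to C6 so that ring A is bridged from C5 to C11 by C6H2–C7(=C8Me2)–C10H2 (C3 and C11 as in 15)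
Conditions: Pd(PPh3)4 (5 mol %), THF (0.01 M), 65 °C
Reagents that add atoms: none
Why: Tsuji–Trost allylation of a strongly acidic carbon pronucleophile with a free allylic alcohol, in which the triketone itself assists ionisation of the tertiary C8–OH, the only free ring carbon C5 (C1 is blocked by the acyl group) attacks the primary terminus C6 of the π-allyl to close the seven-membered ring, and reversible O-allyl isomers drain to the C-allyl product.

Step 10
Reactants: 16 the tricyclic triketone of step 9; 17 geranyl bromide ((2E)-1-bromo-3,7-dimethylocta-2,6-diene)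
Product: 18 5-geranyl triketone, that is 16 carrying at C5 an (E)-geranyl group on the face opposite the C6–C7–C10–C11 bridge (C5 quaternary and configured as in 19)
Conditions: LiHMDS (2.2 equiv), toluene–THF, −78 °C; 17, −78 → 0 °C; aq. HCl work-up
Reagents that add atoms: none
Why: Double deprotonation gives the dienolate in which C5, flanked by the C4 and C9 carbonyls, is the only carbon nucleophile left (C1 carries the acyl group, C3 is quaternary), and it displaces bromide from C1′ of geranyl bromide by SN2 with retention of the 2′E geometry. The closest known reaction type is the alkylative dearomatisation (gem-allylation) of C-prenylated acylphloroglucinols to β-acid-type triketones. No ring is closed here. The new quaternary stereocentre C5 is controlled by the seven-membered ring C3–C4–C5–C6–C7–C10–C11: C6 is held on the C11 face of ring A, so the electrophile can only add to the opposite face and the trans-bridged diastereomer cannot form. The step needs C- over O-alkylation and SN2 over SN2′, which the lithium counter-ion in a weakly polar medium and the primary allylic bromide favour. Quaternisation turns C5 from sp2 to sp3 and thereby makes the final C1–C8 closure geometrically possible.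

Step 11
Reactants: 18 the 5-geranyl triketone of step 10
Product: 19 CNP0313870.1 (target)
Conditions: p-TsOH·H2O (0.5 equiv), CH2Cl2, 0 °C → rt
Reagents that add atoms: none
Why: Biomimetic cation–enol cyclisation, in which protonation of the tetrasubstituted C7=C8 alkene at C7 from its exposed face gives the tertiary C8 cation held above ring A by the seven-membered ring, the enol carbon C1 captures it to close six-membered ring B (type A acylphloroglucinol ring closure), and the cage allows only the C7 and C1 configurations of the target, protonation being reversible for any unproductive C7 epimer.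

**Compound list**

1 | methyl 3,3-dimethylpent-4-enoate | COC(=O)CC(C)(C)C=C | starting material
2 | 3,3-dimethylpent-4-en-1-ol | OCCC(C)(C)C=C | intermediate
3 | 5-iodo-3,3-dimethylpent-1-ene | ICCC(C)(C)C=C | intermediate
4 | dimethyl malonate | COC(=O)CC(=O)OC | starting material
5 | dimethyl 2-(3,3-dimethylpent-4-en-1-yl)propanedioate | COC(=O)C(CCC(C)(C)C=C)C(=O)OC | intermediate
6 | dimethyl (2R)-2-(iodomethyl)-3,3-dimethylcyclopentane-1,1-dicarboxylate | COC(=O)C1(C(=O)OC)CCC(C)(C)[C@H]1CI | intermediate
7 | 2-acetoxy-2-methylpropanoyl chloride | CC(=O)OC(C)(C)C(Cl)=O | starting material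
8 | {[(1R)-2,2-bis(methoxycarbonyl)-5,5-dimethylcyclopentyl]methyl}zinc iodide (not isolated) | COC(=O)C1(C(=O)OC)CCC(C)(C)[C@H]1C[Zn]I | intermediate
9 | dimethyl (2R)-2-(3-acetoxy-3-methyl-2-oxobutyl)-3,3-dimethylcyclopentane-1,1-dicarboxylate | COC(=O)C1(C(=O)OC)CCC(C)(C)[C@H]1CC(=O)C(C)(C)OC(C)=O | intermediate
10 | dimethyl (2R)-2-(3-acetoxy-3-methyl-2-methylidenebutyl)-3,3-dimethylcyclopentane-1,1-dicarboxylate | COC(=O)C1(C(=O)OC)CCC(C)(C)[C@H]1CC(=C)C(C)(C)OC(C)=O | intermediate
11 | (1S,2R)-2-(3-hydroxy-3-methyl-2-methylidenebutyl)-1-(methoxycarbonyl)-3,3-dimethylcyclopentane-1-carboxylic acid (CO2Me cis, CO2H trans to the side chain) | COC(=O)[C@@]1(C(O)=O)CCC(C)(C)[C@H]1CC(=C)C(C)(C)O | intermediate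
12 | 5-methylhexane-2,4-dione | CC(=O)CC(=O)C(C)C | starting material
13 | methyl (1S,2R)-2-(3-hydroxy-3-methyl-2-methylidenebutyl)-1-(imidazole-1-carbonyl)-3,3-dimethylcyclopentane-1-carboxylate (not isolated) | COC(=O)[C@@]1(C(=O)n2ccnc2)CCC(C)(C)[C@H]1CC(=C)C(C)(C)O | intermediate
14 | methyl (1S,2R)-2-(3-hydroxy-3-methyl-2-methylidenebutyl)-3,3-dimethyl-1-(6-methyl-3,5-dioxoheptanoyl)cyclopentane-1-carboxylate (not isolated) | COC(=O)[C@@]1(C(=O)CC(=O)CC(=O)C(C)C)CCC(C)(C)[C@H]1CC(=C)C(C)(C)O | intermediate
15 | (1R)-1-(3-hydroxy-3-methyl-2-methylidenebutyl)-2,2-dimethyl-7-(2-methylpropanoyl)spiro[4.5]decane-6,8,10-trione; C6 carbonyl (core C2) cis to the C1 side chain; drawn as the 6,10-dienol | CC(C)C(=O)C1=C(O)[C@]2(CCC(C)(C)[C@H]2CC(=C)C(C)(C)O)C(O)=CC1=O | intermediate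
16 | tricyclic triketone: trione ring A (core C1–C5, C9) spiro at C3 to the 2,2-dimethylcyclopentane (C3, C11–C14) and bridged from C5 to C11 by C6H2–C7(=C8Me2)–C10H2; C1 isobutyryl; C3 and C11 as in 15; drawn as the C2,C9-dienol | CC(C)C(=O)C1=C(O)[C@@]23CCC(C)(C)[C@H]2CC(=C(C)C)CC(=C1O)C3=O | intermediate
17 | geranyl bromide, (2E)-1-bromo-3,7-dimethylocta-2,6-diene | CC(C)=CCC/C(C)=C/CBr | starting material
18 | 5-geranyl triketone: 16 with an (E)-geranyl group on C5 anti to the C6–C7–C10–C11 bridge (C5 quaternary, configured as in 19); drawn as the C2-enol | CC(C)C(=O)C1=C(O)[C@@]23CCC(C)(C)[C@H]2CC(=C(C)C)C[C@@](C/C=C(\C)CCC=C(C)C)(C1=O)C3=O | intermediate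
19 | CNP0313870.1: 5-[(2E)-geranyl]-1-isobutyryl-8,8,12,12-tetramethyl bicyclo[3.3.1]nonane-2,4,9-trione core in which C3 is joined to C7 by C11H–C10H2 and to C12 by C14H2–C13H2 | CC(C)=CCC/C(C)=C/C[C@@]12C[C@H]3C[C@@H]4C(C)(C)CC[C@]4(C1=O)C(=O)[C@@](C(=O)C(C)C)(C2=O)C3(C)C | target

**Count and risks**

Total steps: 11. Longest linear sequence: 11 (steps 1–11; compounds 4, 7, 12 and 17 enter as purchased).

Steps most likely to fail:

1. Step 11. Capture of the C8 cation by an enol oxygen (cyclic enol ether) or acid-induced cyclisation of the geranyl chain may outrun C1–C8 bond formation. Fallback, from 18 back to 19: replace the proton by iodonium. Treating 18 with I2 and NaHCO3 in MeCN at 0 °C should give, by iodonium-induced carbocyclisation (C1 attacks C8, iodine ends on C7 on the outer face), the 7-iodo derivative of 19, F1. Radical deiodination (Bu3SnH, AIBN, toluene, 80 °C) should then deliver hydrogen to C7 from the only open face and give 19.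

2. Step 9. The π-allyl may be captured at oxygen or intermolecularly, or ionisation of the free tertiary alcohol may be too slow for a seven-membered C-allylation at a still enolisable carbon. Fallback, from 15 back to 18: invert the two alkylations at C5. C-Geranylation of the free ring carbon of 15 (LiHMDS or aqueous KOH, geranyl bromide) should give the 5-geranyl derivative of 15, F2. Pd(0)-catalysed intramolecular allylation then makes C5 quaternary (a dearomatisation-type C-allylation that cannot revert), with the tether again placing C6 syn to C11, and gives 18 directly.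

3. Step 4. Ring closure at the unhindered terminal alkene carbon (6-endo) may compete with 5-exo attack at the neopentyl-type internal carbon, and enantioselectivity may erode next to the gem-dimethyl group. Fallback, from 5 back to 6: iodination of 5 (NaH, N-iodosuccinimide) gives dimethyl 2-iodo-2-(3,3-dimethylpent-4-en-1-yl)propanedioate F3. Iodine atom-transfer radical cyclisation (Et3B/O2), which is reliably 5-exo, gives racemic dimethyl 2-(iodomethyl)-3,3-dimethylcyclopentane-1,1-dicarboxylate F4. Preparative chromatography on a chiral stationary phase then supplies (R)-6.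

Further compounds
F1 | step 11 | 7-iodo derivative of 19 (iodine in place of H on C7) | CC(C)=CCC/C(C)=C/C[C@@]12C[C@@]3(I)C[C@@H]4C(C)(C)CC[C@]4(C1=O)C(=O)[C@@](C(=O)C(C)C)(C2=O)C3(C)C
F2 | step 9 | 5-geranyl derivative of 15 (geranyl on the free ring carbon, drawn as dienol) | CC(C)C(=O)C1=C(O)[C@]2(CCC(C)(C)[C@H]2CC(=C)C(C)(C)O)C(O)=C(C/C=C(\C)CCC=C(C)C)C1=O
F3 | step 4 | dimethyl 2-iodo-2-(3,3-dimethylpent-4-en-1-yl)propanedioate | COC(=O)C(I)(CCC(C)(C)C=C)C(=O)OC
F4 | step 4 | racemic dimethyl 2-(iodomethyl)-3,3-dimethylcyclopentane-1,1-dicarboxylate | COC(=O)C1(C(=O)OC)CCC(C)(C)C1CI
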